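**Plan**

1. Numbering is that of the bicyclo[3.3.1]nonane core: C1 is the prenyl bridgehead, C5 the geranyl bridgehead, C9 the bridging ketone; ring A is C1–C2–C3–C4–C5–C9 (the acylated, enolised triketone) and ring B is C1–C9–C5–C6–C7–C8.
2. Retrosynthesis: one transform cuts C1–C8 (the bond between the two quaternary carbons, opening ring B) together with C7–CH2(prenyl). This leaves a monocyclic dearomatised acylphloroglucinol with geranyl and prenyl on C5. Then C5–geranyl, the two aryl–prenyl bonds and the aryl–C(=O) bond are cut back to phloroglucinol.
3. Enabling feature: the C7(H)(prenyl)–C8(CH3)2 unit of ring B is a C5 prenyl group alkylated at its CH carbon by a dimethylallyl cation. C8 is the tertiary cation this creates, and C1, the carbon between the C2 and C9 carbonyls of ring A, is the enol carbon held beside it.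
4. Forward: ring A comes from phloroglucinol by acylation, double C-prenylation and dearomatising C-geranylation at one of two symmetry-equivalent carbons. Ring B is closed last by a prenyltransferase, which adds the last C5 unit and forms C1–C8 in the same event.
5. Stereochemistry: C5 is made racemic and selected in the enzymatic step (kinetic resolution). C1 is dictated by C5 through the bridging geometry. C7 is set by the enzyme-controlled face of prenyl transfer (new prenyl endo, cis to the C2–C4 bridge).

Key step: step 4

Assumption: the prenyltransferase is a recombinant membrane-bound enzyme of the UbiA family (an orthologue or engineered variant of the bicycle-forming prenyltransferase of hyperforin biosynthesis, ideally from a plant that makes 7-endo type B acylphloroglucinols), used as yeast microsomes and counted as a catalyst; descriptors refer to the tautomers drawn, and the enantiomer of the racemic step-3 product that is converted in step 4 is the (4S)-form, CC(C)=CCC/C(C)=C/C[C@]1(CC=C(C)C)C(O)=C(C(=O)c2cccc(O)c2)C(=O)C(CC=C(C)C)=C1O.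

**Route**

Step 1
Reactants: 1 phloroglucinol; 2 3-hydroxybenzonitrile
Product: 4 2,3',4,6-tetrahydroxybenzophenone, via ketiminium chloride 3 (not isolated)
Conditions: ZnCl2, HCl (g), Et2O, 0 °C to rt; then H2O, 100 °C
Reagents that add atoms: water, O
Why: Houben–Hoesch reaction: the nitrilium species from 2, ZnCl2 and HCl should acylate the threefold-activated ring of 1 only once, because the ketiminium salt 3 is deactivated, and hydrolysis gives the ketone, the symmetry of 1 leaving no regiochemical question.

Step 2
Reactants: 4 2,3',4,6-tetrahydroxybenzophenone; 5 prenyl bromide (1-bromo-3-methylbut-2-ene)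
Product: 6 (3-hydroxyphenyl)[2,4,6-trihydroxy-3,5-bis(3-methylbut-2-en-1-yl)phenyl]methanone
Conditions: 5 (2.1 equiv), 10% aq. KOH, 0 °C
Reagents that add atoms: none
Why: Aromatic C-prenylation of a phloroglucinolate in water: hydrogen bonding to the phenoxide oxygens suppresses O-alkylation, the two ring CH carbons flanked by oxygens are the most nucleophilic sites, and the isolated, hydrated 3'-phenoxide is expected to react more slowly.

Step 3
Reactants: 6 (3-hydroxyphenyl)[2,4,6-trihydroxy-3,5-bis(3-methylbut-2-en-1-yl)phenyl]methanone; 7 geranyl bromide [(2E)-1-bromo-3,7-dimethylocta-2,6-diene]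
Product: 8 rac-3,5-dihydroxy-2-(3-hydroxybenzoyl)-4-[(2E)-3,7-dimethylocta-2,6-dien-1-yl]-4,6-bis(3-methylbut-2-en-1-yl)cyclohexa-2,5-dien-1-one
Conditions: LiN(SiMe3)2 (4.2 equiv), THF, 0 °C; then 7 (1.1 equiv), 0 °C to rt
Reagents that add atoms: none
Why: Alkylative dearomatisation of a 3,5-dialkyl acylphloroglucinol: the lithium phenoxides flanking a prenyl-bearing ring carbon direct the allylic bromide to that carbon (SN2, E geometry kept), the two such carbons are equivalent by symmetry so only one constitution should arise, and the new quaternary centre is formed racemic.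

Step 4
Reactants: 8 rac-3,5-dihydroxy-2-(3-hydroxybenzoyl)-4-[(2E)-3,7-dimethylocta-2,6-dien-1-yl]-4,6-bis(3-methylbut-2-en-1-yl)cyclohexa-2,5-dien-1-one (the (4S)-enantiomer is the one converted); 9 dimethylallyl diphosphate (triammonium salt)
Product: 10 (1S,5S,7S)-5-[(2E)-3,7-dimethylocta-2,6-dien-1-yl]-4-hydroxy-3-(3-hydroxybenzoyl)-8,8-dimethyl-1,7-bis(3-methylbut-2-en-1-yl)bicyclo[3.3.1]non-3-ene-2,9-dione (the target)
Conditions: UbiA-type aromatic prenyltransferase (recombinant, yeast microsomes), 9 (excess), MgCl2, Tris-HCl buffer pH 7.5, 5% DMSO, 30 °C
Reagents that add atoms: none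
Why: Proposed new method: the magnesium-bound diphosphate of 9 ionises in the active site to the dimethylallyl cation, the double bond of the C5 prenyl group of (4S)-8 attacks it through its CH carbon (new C7–CH2 bond), and the tertiary cation left at the gem-dimethyl carbon C8 is captured by C1, the prenyl-bearing carbon of the enolised C2/C9 diketone, with loss of the enol proton; the closest known reaction type is the UbiA-type prenyltransferase step of hyperforin biosynthesis that prenylates a side-chain double bond of a dearomatised acylphloroglucinol and closes the bicyclo[3.3.1]nonane core, whose non-enzymatic relative is the acid-mediated cation cyclisation of lavandulyl-substituted dearomatised acylphloroglucinols. Ring B closes in a 6-endo-trig mode with respect to the attacked C7=C8 double bond (6-enolendo with respect to the C9=C1 enol). C5 is selected by kinetic resolution, the chiral pocket being expected to accept only the enantiomer whose prenyl group lies under the diphosphate site, so that no more than half of racemic 8 can be converted and the (4R)-enantiomer should be left behind. C1 follows from C5, because the three-atom tether C6–C7–C8 can reach C1 only on the ring face to which it is attached. C7 is set by the enzyme, which must hold the side chain in a boat-like fold so that anti addition of the dimethylallyl cation and of C1 across the double bond leaves the new prenyl group endo, cis to the C2–C4 bridge. The step needs the C5 prenyl double bond to be chosen over those of the geranyl and C1 prenyl groups, and C1 to be chosen over C3 and the enol oxygens as the cation trap; the first is secured by the placing of 9 in the active site, the second by the substrate (C1 is more nucleophilic and less hindered than the acyl-bearing C3) and by the pocket geometry.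

**Compound list**

1 | phloroglucinol (benzene-1,3,5-triol) | Oc1cc(O)cc(O)c1 | starting material
2 | 3-hydroxybenzonitrile | N#Cc1cccc(O)c1 | starting material
3 | (3-hydroxyphenyl)(2,4,6-trihydroxyphenyl)methaniminium chloride (ketiminium chloride) | [NH2+]=C(c1cccc(O)c1)c1c(O)cc(O)cc1O.[Cl-] | intermediate
4 | 2,3',4,6-tetrahydroxybenzophenone | O=C(c1cccc(O)c1)c1c(O)cc(O)cc1O | intermediate
5 | prenyl bromide (1-bromo-3-methylbut-2-ene) | CC(C)=CCBr | starting material
6 | (3-hydroxyphenyl)[2,4,6-trihydroxy-3,5-bis(3-methylbut-2-en-1-yl)phenyl]methanone | O=C(c1cccc(O)c1)c1c(O)c(CC=C(C)C)c(O)c(CC=C(C)C)c1O | intermediate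
7 | geranyl bromide, (2E)-1-bromo-3,7-dimethylocta-2,6-diene | CC(C)=CCC/C(C)=C/CBr | starting material
8 | rac-3,5-dihydroxy-2-(3-hydroxybenzoyl)-4-[(2E)-3,7-dimethylocta-2,6-dien-1-yl]-4,6-bis(3-methylbut-2-en-1-yl)cyclohexa-2,5-dien-1-one (racemic at C4) | CC(C)=CCC/C(C)=C/CC1(CC=C(C)C)C(O)=C(C(=O)c2cccc(O)c2)C(=O)C(CC=C(C)C)=C1O | intermediate
9 | dimethylallyl diphosphate, triammonium salt | CC(C)=CCOP(=O)([O-])OP(=O)([O-])[O-].[NH4+].[NH4+].[NH4+] | starting material
10 | (1S,5S,7S)-5-[(2E)-3,7-dimethylocta-2,6-dien-1-yl]-4-hydroxy-3-(3-hydroxybenzoyl)-8,8-dimethyl-1,7-bis(3-methylbut-2-en-1-yl)bicyclo[3.3.1]non-3-ene-2,9-dione (7-prenyl endo) | CC(C)=CCC/C(C)=C/C[C@]12C[C@H](CC=C(C)C)C(C)(C)[C@](CC=C(C)C)(C(=O)C(C(=O)c3cccc(O)c3)=C1O)C2=O | target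

**Step count and risks**

Total step count: 4. Longest linear sequence: 4 steps (1 → 4 → 6 → 8 → 10).

Steps most likely to fail:

Step 4 (Proposed new method). The enzyme may not turn over this substrate. Prenyl transfer may go to the geranyl double bond or to oxygen. The cation may be trapped at C3 or by an enol oxygen. The enzyme may fail to discriminate the enantiomers of 8, or may fold the side chain chair-like and give the 7-exo series. The fallback uses known chemistry, sets out from 4 and comes back at 10. C-Prenylation of 4 with one equivalent of 5 (aq. KOH) should give (3-hydroxyphenyl)[2,4,6-trihydroxy-3-(3-methylbut-2-en-1-yl)phenyl]methanone F1. C-Geranylation of F1 with 7 at the remaining ring CH should give the geranyl prenyl benzophenone F2. (R)-Lavandulol F3 (purchased, or from the racemate by lipase resolution) is converted with I2, PPh3 and imidazole (Appel reaction) into (R)-lavandulyl iodide F4. Alkylative dearomatisation of F2 with F4 (LiN(SiMe3)2, THF) at the geranyl-bearing carbon is not controlled in regiochemistry or at the new quaternary centre. The required isomer, the lavandulyl triketone F5, would have to be separated by chromatography from its regioisomer and its epimer; C7 is already fixed in it by the lavandulyl unit. Neat HCO2H at room temperature should then protonate the isopropenyl group to the same C8 tertiary cation, which C1 traps to close the C1–C8 bond and give 10 (acid-mediated cation cyclisation).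

Step 3. O-Alkylation of the phenoxides (the 3'-phenoxide included), alkylation at the acyl-bearing carbon or a second alkylation may compete with the wanted C-alkylation. The fallback sets out from 6 and comes back at 8. A Tsuji–Trost allylation with geranyl acetate F6, Pd(PPh3)4 (zerovalent palladium) and Et3N in THF replaces the strong-base SN2 reaction. The pi-geranyl palladium electrophile should react at the soft ring carbon at its less substituted terminus, and O-allylation is reversible under the catalyst.

Step 2. Over-alkylation to dearomatised geminal diprenyl products, incomplete alkylation and O-prenylation at the 3'-oxygen may erode the wanted double C-prenylation. The fallback sets out from 4 and comes back at 6. A Friedel–Crafts prenylation with 2-methylbut-3-en-2-ol F7 and BF3·OEt2 in dioxane runs on the un-ionised phenol by electrophilic aromatic substitution, so that no phenoxide is present to be O-alkylated.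

**Further compounds**

F1 | step 4 | (3-hydroxyphenyl)[2,4,6-trihydroxy-3-(3-methylbut-2-en-1-yl)phenyl]methanone | O=C(c1cccc(O)c1)c1c(O)cc(O)c(CC=C(C)C)c1O
F2 | step 4 | {3-[(2E)-3,7-dimethylocta-2,6-dien-1-yl]-2,4,6-trihydroxy-5-(3-methylbut-2-en-1-yl)phenyl}(3-hydroxyphenyl)methanone (geranyl prenyl benzophenone) | CC(C)=CCC/C(C)=C/Cc1c(O)c(CC=C(C)C)c(O)c(C(=O)c2cccc(O)c2)c1O
F3 | step 4 | (R)-lavandulol, (2R)-5-methyl-2-(prop-1-en-2-yl)hex-4-en-1-ol | OC[C@H](CC=C(C)C)C(C)=C
F4 | step 4 | (R)-lavandulyl iodide, (2R)-1-iodo-5-methyl-2-(prop-1-en-2-yl)hex-4-ene | IC[C@H](CC=C(C)C)C(C)=C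
F5 | step 4 | lavandulyl triketone: analogue of 8 with the prenyl group on the quaternary ring carbon replaced by the (R)-lavandulol-derived CH2CH(prenyl)C(CH3)=CH2 chain, quaternary carbon configured as C5 of 10, side-chain stereocentre (S) | CC(C)=CCC/C(C)=C/C[C@]1(C[C@H](CC=C(C)C)C(C)=C)C(O)=C(C(=O)c2cccc(O)c2)C(=O)C(CC=C(C)C)=C1O
F6 | step 3 | geranyl acetate, (2E)-3,7-dimethylocta-2,6-dien-1-yl acetate | CC(C)=CCC/C(C)=C/COC(C)=O
F7 | step 2 | 2-methylbut-3-en-2-ol | C=CC(C)(C)O
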